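Readings and results are simulated from invented constants, and the scatter is random.

- I start from what the protic impurity leaves behind. Each protic impurity turns one starting material into quenched substrate, and its charge is 5.00% of the starting material, so it is the limiting reagent of that step.
- That leaves 95.0% as the target ceiling, the share of the charged starting material that the quench cannot take. The catalyst, at 0.05 mol%, holds too little to count. So once the protic impurity is used up, target equals the ceiling minus the starting material left.

| setting | Friday's | Tuesday's | Thursday's | delta | zeta | epsilon | gamma |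
|---|---|---|---|---|---|---|---|
| starting material | 0.80 M | 0.80 M | 0.80 M | 0.80 M | 0.80 M | 0.80 M | 0.80 M |
| second substrate | 0.50 equiv | 0.75 equiv | 1 equiv | 1.00 equiv | 1.00 equiv | 1.00 equiv | 1.00 equiv |
| protic impurity | 0.040 M | 0.040 M | 0.080 M | 0.0400 M | 0.0400 M | 0.0400 M | 0.0400 M |
| free catalyst | 0.05 mol% | 0.05 mol% | 0.05 mol% | 0.05 mol% | 0.05 mol% | 0.05 mol% | 0.05 mol% |
| temperature | −25 °C | 8 °C | −25 °C |  | 20 °C | −10 °C | −40 °C |
| remark | run made earlier | run made earlier | run made earlier | at −40 °C until 8.0 h, from then on at 20 °C |  |  |  |
| time |  |  |  | 40 h | 40 h | 40 h | 40 h |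

| run | time / h | target / % |
|---|---|---|
| Friday's | 20.0 | 1.2 |
| Friday's | 60.0 | 1.7 |
| Friday's | 120 | 2.9 |
| Friday's | 144 | 1.7 |
| Friday's | 240 | 5.2 |
| Tuesday's | 10.0 | 6.7 |
| Tuesday's | 20.0 | 12.3 |
| Tuesday's | 25.0 | 15.3 |
| Tuesday's | 40.0 | 24.9 |
| Tuesday's | 50.0 | 31.0 |
| Thursday's | 20.0 | 0 |
| Thursday's | 40.0 | 0.8 |
| Thursday's | 60.0 | 0.1 |
| Thursday's | 120 | 1.6 |
| Thursday's | 240 | 3.2 |

(each reading ± 0.5 percentage points)

- the analysis behind the earlier runs scatters by 0.5 percentage points, standard deviation
- steps under discussion: starting material + free catalyst <-> catalyst intermediate A; catalyst intermediate A -> free catalyst + target; second substrate + free catalyst <-> catalyst intermediate B; catalyst intermediate B -> free catalyst + second product; starting material + protic impurity -> quenched substrate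

* the flask that comes out highest in amount of target, in percent of the starting material charged, or "all alike" when all lie within 1.5 percentage points (delta / zeta / epsilon / gamma / all alike)
* target at the end, in percent of the starting material charged, delta
* target at the end, in percent of the starting material charged, zeta
* target at the end, in percent of the starting material charged, epsilon
* target at the end, in percent of the starting material charged, gamma

- The readings show how far below the ceiling a flask stands at a given time. Tuesday's run at 8 °C reads 12.3% at 20.0 h and twice that at 40.0 h, so its target still climbs on a nearly straight line.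
- Friday's run at −25 °C reads 1.2% at 20.0 h, which is far less than Tuesday's run at that time, and these two runs differ both in temperature and in second substrate.
- My own reckoning is a bracket and a ranking, not a point. I expect zeta, at 20 °C, to stand highest, above Tuesday's 24.9% and below the ceiling of 95.0%. I expect delta next, with its first 8.0 h at −40 °C, then epsilon, then gamma.
- The forecast agrees on the ranking and commits to numbers: zeta highest, with 57% for zeta, 47% for delta, 3.1% for epsilon and 0.1% for gamma. Its zeta figure is a projected rate “trimmed to 57% for depletion and quench”.
- The flasks give 49.6% in zeta, 41.4% in delta, 4.26% in epsilon and 0.0717% in gamma, so zeta is highest. The forecast stands 7.4 percentage points above zeta and 5.6 points above delta.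

    starting material + free catalyst ⇌ catalyst intermediate A (K = 2.00 L mol⁻¹, k = 910 L mol⁻¹ h⁻¹, Ea = 35.0 kJ mol⁻¹, ΔH = −38.0 kJ mol⁻¹)
    catalyst intermediate A → free catalyst + target (k = 73.0 h⁻¹, Ea = 72.0 kJ mol⁻¹)
    second substrate + free catalyst ⇌ catalyst intermediate B (K = 1.40 L mol⁻¹, k = 140 L mol⁻¹ h⁻¹, Ea = 45.0 kJ mol⁻¹, ΔH = 21.0 kJ mol⁻¹)
    catalyst intermediate B → free catalyst + second product (k = 27.0 h⁻¹, Ea = 83.0 kJ mol⁻¹)
    starting material + protic impurity → quenched substrate (k = 0.380 L mol⁻¹ h⁻¹, Ea = 62.0 kJ mol⁻¹)
    (constants at 20 °C)

- At 40.0 h zeta still holds 45% of its starting material, with protic impurity down to 0.023% and quenched substrate at 5.00%, so the ceiling minus that leftover gives 50.0%, beside the 49.6% of target it holds. The gap under the ceiling in zeta is unfinished conversion, with the reading time and the reverse step from catalyst intermediate A as two parts of it acting together: from 49.6%, zeta goes to 95.0% when read at 400 h, and to 90.4% at the asked time with that reverse step taken away. In the neighbour of delta charged with 0.250 equiv of second substrate, the same subtraction from 44.3% left gives 50.7%, and that flask holds 50.7% target.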